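- Late in the beta run the readings stand still: target reads 35.6% at 2.08 d and 35.9% at 5.00 d. So we work from that plateau.

in all of them: second nucleophile 1.11 M

| flask | starting material | first nucleophile | remark | time |
|---|---|---|---|---|
| beta | 0.50 M | 1.33 M | run made earlier |  |
| epsilon | 1.1 M | 1.33 M | run made earlier |  |
| gamma | 0.74 M | 0.67 M | run made earlier |  |
| flask | 0.74 M | 1.33 M |  | 4.0 d |

- beta (time / d: target / %, other capture product / %): 0.417: 30.7, 21.5; 0.625: 33.5, 24.4; 0.833: 35.8, 25.6; 1.25: 33.5, 22.8; 2.08: 35.6, 26.4; 3.00: 35.7, 23.7; 5.00: 35.9, 25.2
- epsilon (time / d: target / %, other capture product / %): 0.417: 29.2, 20.5; 0.625: 33.0, 24.0; 0.833: 34.9, 22.8; 1.25: 35.7, 23.4; 2.08: 34.5, 22.2; 3.00: 35.2, 22.0; 5.00: 33.8, 23.2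
- gamma (time / d: target / %, other capture product / %): 1.04: 23.7, 28.2; 2.08: 21.7, 27.3; 3.00: 21.0, 27.2; 4.00: 21.6, 28.0; 5.00: 21.9, 26.9

(scatter of a reading: 1 percentage point)



- share of target in target plus other capture product at 10 min
- share of target in target plus other capture product at 4.0 h
- share of target in target plus other capture product at 4.0 d
- which of target and other capture product there is more of at 4.0 d

- Fastest rung: we follow one molecule of starting material and suppose that it passes through a short-lived intermediate. That intermediate reaches a fork, where first nucleophile makes target and second nucleophile makes other capture product. No reading shows this step directly.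
- Next rung: in beta, 14.5% of the final target was still to come at 0.417 d. This reads as a half-life of about 0.150 d for the consumption of starting material, so 2.08 d is 13.9 such half-lives.
- Slowest rung: on the plateau at 3.00 d and 5.00 d, beta and epsilon together read a ratio of target to other capture product of 1.49. Gamma, with about half the first nucleophile, reads 0.793, about half of that ratio.
- We therefore carry s = 1.12 /M, the plateau ratio of target to other capture product per molar of first nucleophile, with second nucleophile held at 1.11 M.
- The flask has the nucleophile charges of beta and epsilon, so s gives it a share of 59.9% at 4.0 d, with target ahead. Both early times stand before the first reading, so we commit to no number for them.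
- The forecast gives 59.7%, 59.6% and 59.5%, with target ahead, holding that “the products do not interconvert”; its late share stands close to ours.
- The flask gives 30.8%, 44.6% and 60.1%, with target ahead at 35.7% against 23.7%.

    starting material → intermediate (k = 0.194 /h)
    first nucleophile + intermediate → target (k = 112 /M/h)
    second nucleophile + intermediate → other capture product (k = 311 /M/h)
    intermediate → solvolysis product (k = 152 /h)
    intermediate → side product (k = 0.159 /h)
    second nucleophile → decomposed reagent (k = 0.329 /h)

- The flask's final totals give 1.13 /M, where we carried 1.12 /M. Its share climbs on the way, and second nucleophile stands at 2.61% of its charge at 0.400 d, first nucleophile at 84.0%. So s describes final totals and not each moment. The neighbouring flask keeps every other charge but holds 2.3 M of first nucleophile. There s gives a ratio of 2.58 and a share of 72.0%, and its simulated share at 4.0 d is 71.3%.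

The data come from a simulation for an exercise; noise was put on by code.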